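**Strategy.** Everything rests on cutting the piperidine ring at C2'–C3' and N1'–C6'. The feature exploited is that C2' is a benzylic amine carbon tied to N1' through the four-carbon chain C3'–C6' and sits on C6 of ring A between two equivalent oxygens (C5, C7), so it can come from the formyl carbon of symmetrical phloroglucinaldehyde. In one operation a 4-chlorobutyl Grignard reagent adds to an (S)-tert-butanesulfinyl aldimine, setting C2' as R, and the nitrogen then displaces chloride to close the ring. The precursor is the E-sulfinimine of 2,6-bis(benzyloxy)-4-(triisopropylsilyloxy)benzaldehyde, whose para oxygen is later freed alone to carry the C2–C4 unit of ring C.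

Key step: step 5

Assumption: in toluene the Grignard addition follows the sulfinyl-oxygen-chelated chair model despite the two ortho benzyloxy groups, so the (S)-auxiliary gives (R)-C2'; the sulfinyl diastereomers of 9 should be separable on silica in any case.

**Route**

Step 1
Reactants: 1 2,4,6-trihydroxybenzaldehyde
Product: 2 2,6-dihydroxy-4-(triisopropylsilyloxy)benzaldehyde
Conditions: TIPSCl (1.05 equiv), imidazole, DMF, 0 °C
Reagents that add atoms: triisopropylsilyl chloride, CC(C)[Si](Cl)(C(C)C)C(C)C
Why: Silyl chloride/imidazole O-silylation should pick the 4-hydroxyl, which is the most acidic (para to the formyl group) and the only one neither crowded nor hydrogen-bonded by the neighbouring carbonyl, and the bulk of the triisopropylsilyl group reinforces that preference.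

Step 2
Reactants: 2 2,6-dihydroxy-4-(triisopropylsilyloxy)benzaldehyde
Product: 3 2,6-bis(benzyloxy)-4-(triisopropylsilyloxy)benzaldehyde
Conditions: BnOH (2.4 equiv), PPh3, DIAD, THF, 0 °C → rt
Reagents that add atoms: benzyl alcohol, OCc1ccccc1
Why: Mitsunobu etherification alkylates both remaining phenols under neutral conditions, so no phenoxide or carbonate is present that could cleave or shift the aryl silyl ether.

Step 3
Reactants: 3 2,6-bis(benzyloxy)-4-(triisopropylsilyloxy)benzaldehyde; 4 (S)-tert-butanesulfinamide
Product: 5 (S,E)-N-[2,6-bis(benzyloxy)-4-(triisopropylsilyloxy)benzylidene]-2-methylpropane-2-sulfinamide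
Conditions: Ti(OEt)4 (2 equiv), THF, 65 °C
Reagents that add atoms: none
Why: Ti(OEt)4-mediated condensation of an aldehyde with tert-butanesulfinamide (sulfinimine formation), in which the titanium alkoxide activates the hindered, electron-rich carbonyl and takes up the water, should give the E-aldimine without touching the sulfur stereocentre.

Step 4
Reactants: 6 1-bromo-4-chlorobutane
Product: 7 4-chlorobutylmagnesium bromide (solution, used directly)
Conditions: Mg, I2 (cat.), Et2O, 25–35 °C
Reagents that add atoms: magnesium, [Mg]
Why: Grignard formation by insertion of magnesium into the weaker C–Br bond, the primary C–Cl bond being inert at this temperature and the four-carbon spacing disfavouring ring closure of the reagent itself.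

Step 5
Reactants: 5 (S,E)-N-[2,6-bis(benzyloxy)-4-(triisopropylsilyloxy)benzylidene]-2-methylpropane-2-sulfinamide; 7 4-chlorobutylmagnesium bromide
Product: 9 (R)-2-[2,6-bis(benzyloxy)-4-(triisopropylsilyloxy)phenyl]-1-[(S)-tert-butylsulfinyl]piperidine, via open-chain bromomagnesium sulfinamide adduct 8 (not isolated)
Conditions: 7 (2 equiv), toluene, −78 → −20 °C; then KN(SiMe3)2 (1.5 equiv), THF, 0 → 40 °C
Reagents that add atoms: none
Why: The Grignard reagent adds 1,2 to the C=N bond of 5 (addition of an organomagnesium reagent to an N-tert-butanesulfinyl aldimine), forming C2'–C3'; in toluene magnesium is bound to the sulfinyl oxygen and the alkyl group is passed on through a six-membered chair transition state with tert-butyl equatorial. This delivers the chain to the Re face of the (S,E)-aldimine, so the sulfur stereocentre of the auxiliary sets C2' as R (priorities N > aryl > chain > H). KN(SiMe3)2 in THF then converts the magnesium sulfinamide 8 into the more nucleophilic potassium salt, which displaces the primary chloride by intramolecular SN2 in a 6-exo-tet closure, forming N1'–C6' and the piperidine ring. The closest known reaction type is the addition of halogen-bearing carbon chains to sulfinyl imines followed by base-induced cyclisation to 2-substituted pyrrolidines and piperidines. The step needs facial selectivity and N- over O-alkylation: the first rests on the auxiliary and the E-geometry, the two identical ortho benzyloxy groups making both aryl rotamers equivalent, and the second on ring size, since O-alkylation would require an eight-membered ring. Silyl and benzyl ethers are inert to both bases.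

Step 6
Reactants: 9 (R)-2-[2,6-bis(benzyloxy)-4-(triisopropylsilyloxy)phenyl]-1-[(S)-tert-butylsulfinyl]piperidine
Product: 11 (R)-2-[2,6-bis(benzyloxy)-4-(triisopropylsilyloxy)phenyl]-1-methylpiperidine, via secondary amine hydrochloride 10 (not isolated)
Conditions: HCl (4 M in dioxane), MeOH, 0 °C; evaporate; then 37% aq. HCHO, NaBH(OAc)3, NaOAc, ClCH2CH2Cl, rt
Reagents that add atoms: formaldehyde, C=O
Why: Acidic methanolysis cleaves the N–S bond of the sulfinamide without touching C2', and the resulting secondary amine is methylated by reductive amination with formaldehyde and NaBH(OAc)3 while every oxygen is still capped, so no Mannich reaction on ring A can compete.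

Step 7
Reactants: 11 (R)-2-[2,6-bis(benzyloxy)-4-(triisopropylsilyloxy)phenyl]-1-methylpiperidine
Product: 12 3,5-bis(benzyloxy)-4-[(R)-1-methylpiperidin-2-yl]phenol
Conditions: Bu4NF, AcOH, THF, 0 °C
Reagents that add atoms: none
Why: Fluoride-mediated desilylation, driven by the Si–F bond, frees only the para oxygen because benzyl ethers do not respond to fluoride, and the acetic acid buffer avoids a basic phenoxide para to the benzylic amine.

Step 8
Reactants: 12 3,5-bis(benzyloxy)-4-[(R)-1-methylpiperidin-2-yl]phenol; 13 ethyl (R)-3-hydroxy-3-phenylpropanoate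
Product: 14 ethyl (S)-3-{3,5-bis(benzyloxy)-4-[(R)-1-methylpiperidin-2-yl]phenoxy}-3-phenylpropanoate
Conditions: 13 (1.3 equiv), PPh3, DIAD, toluene, 0 °C → rt
Reagents that add atoms: none
Why: Mitsunobu etherification, in which the phenol displaces the activated secondary benzylic oxyphosphonium group of 13 by SN2 with inversion, turning the (R)-carbinol carbon into the (S)-configured benzylic aryl ether that becomes C2; the phenol is unhindered because both benzyloxy groups are meta to it.

Step 9
Reactants: 14 ethyl (S)-3-{3,5-bis(benzyloxy)-4-[(R)-1-methylpiperidin-2-yl]phenoxy}-3-phenylpropanoate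
Product: 15 (S)-3-{3,5-bis(benzyloxy)-4-[(R)-1-methylpiperidin-2-yl]phenoxy}-3-phenylpropanoic acid
Conditions: LiOH·H2O, THF/H2O, 0 °C → rt; then aq. HCl to pH 7
Reagents that add atoms: lithium hydroxide (hydroxide oxygen), [Li+].[OH-]
Why: Ester saponification with LiOH at low temperature is faster than α-deprotonation, so the β-aryloxy group should not be eliminated and neither stereocentre is touched.

Step 10
Reactants: 15 (S)-3-{3,5-bis(benzyloxy)-4-[(R)-1-methylpiperidin-2-yl]phenoxy}-3-phenylpropanoic acid
Product: 17 (S)-5,7-bis(benzyloxy)-6-[(R)-1-methylpiperidin-2-yl]-2-phenylchroman-4-one, via mixed trifluoroacetic anhydride 16 (not isolated)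
Conditions: CF3CO2H (2 equiv), then (CF3CO)2O, CH2Cl2, 0 °C → rt
Reagents that add atoms: none
Why: Intramolecular Friedel–Crafts acylation through the mixed trifluoroacetic anhydride closes ring C in a six-membered mode onto either of the two equivalent ring-A carbons ortho to the ether oxygen, each activated by three alkoxy groups so that no metal Lewis acid is needed and the benzyl ethers survive, while prior protonation of the amine keeps it from being acylated and the C2 stereocentre takes no part in the bond made.

Step 11
Reactants: 17 (S)-5,7-bis(benzyloxy)-6-[(R)-1-methylpiperidin-2-yl]-2-phenylchroman-4-one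
Product: 18 (S)-5,7-dihydroxy-6-[(R)-1-methylpiperidin-2-yl]-2-phenylchroman-4-one (CNP0404761.1)
Conditions: H2 (1 atm), 10% Pd/C, EtOAc/MeOH, rt
Reagents that add atoms: none
Why: Catalytic hydrogenolysis removes the two primary benzyl aryl ethers, which cleave much faster than the secondary, ring-held benzylic C2–O1 and C2'–N1' bonds, so stopping after uptake of two equivalents of hydrogen should leave both stereocentres and the ketone intact.

**Compound list**

1 | 2,4,6-trihydroxybenzaldehyde | O=Cc1c(O)cc(O)cc1O | starting material
2 | 2,6-dihydroxy-4-(triisopropylsilyloxy)benzaldehyde | O=Cc1c(O)cc(O[Si](C(C)C)(C(C)C)C(C)C)cc1O | intermediate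
3 | 2,6-bis(benzyloxy)-4-(triisopropylsilyloxy)benzaldehyde | O=Cc1c(OCc2ccccc2)cc(O[Si](C(C)C)(C(C)C)C(C)C)cc1OCc1ccccc1 | intermediate
4 | (S)-tert-butanesulfinamide | CC(C)(C)[S@](=O)N | starting material
5 | (S,E)-N-[2,6-bis(benzyloxy)-4-(triisopropylsilyloxy)benzylidene]-2-methylpropane-2-sulfinamide | CC(C)(C)[S@](=O)/N=C/c1c(OCc2ccccc2)cc(O[Si](C(C)C)(C(C)C)C(C)C)cc1OCc1ccccc1 | intermediate
6 | 1-bromo-4-chlorobutane | ClCCCCBr | starting material
7 | 4-chlorobutylmagnesium bromide | ClCCCC[Mg]Br | intermediate
8 | bromomagnesium salt of (S)-N-{(R)-1-[2,6-bis(benzyloxy)-4-(triisopropylsilyloxy)phenyl]-5-chloropentyl}-2-methylpropane-2-sulfinamide | CC(C)(C)[S@](=O)N([Mg]Br)[C@H](CCCCCl)c1c(OCc2ccccc2)cc(O[Si](C(C)C)(C(C)C)C(C)C)cc1OCc1ccccc1 | intermediate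
9 | (R)-2-[2,6-bis(benzyloxy)-4-(triisopropylsilyloxy)phenyl]-1-[(S)-tert-butylsulfinyl]piperidine | CC(C)(C)[S@](=O)N1CCCC[C@@H]1c1c(OCc2ccccc2)cc(O[Si](C(C)C)(C(C)C)C(C)C)cc1OCc1ccccc1 | intermediate
10 | (R)-2-[2,6-bis(benzyloxy)-4-(triisopropylsilyloxy)phenyl]piperidine hydrochloride | [Cl-].[NH2+]1CCCC[C@@H]1c1c(OCc2ccccc2)cc(O[Si](C(C)C)(C(C)C)C(C)C)cc1OCc1ccccc1 | intermediate
11 | (R)-2-[2,6-bis(benzyloxy)-4-(triisopropylsilyloxy)phenyl]-1-methylpiperidine | CN1CCCC[C@@H]1c1c(OCc2ccccc2)cc(O[Si](C(C)C)(C(C)C)C(C)C)cc1OCc1ccccc1 | intermediate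
12 | 3,5-bis(benzyloxy)-4-[(R)-1-methylpiperidin-2-yl]phenol | CN1CCCC[C@@H]1c1c(OCc2ccccc2)cc(O)cc1OCc1ccccc1 | intermediate
13 | ethyl (R)-3-hydroxy-3-phenylpropanoate | CCOC(=O)C[C@@H](O)c1ccccc1 | starting material
14 | ethyl (S)-3-{3,5-bis(benzyloxy)-4-[(R)-1-methylpiperidin-2-yl]phenoxy}-3-phenylpropanoate | CN1CCCC[C@@H]1c1c(OCc2ccccc2)cc(O[C@@H](CC(=O)OCC)c2ccccc2)cc1OCc1ccccc1 | intermediate
15 | (S)-3-{3,5-bis(benzyloxy)-4-[(R)-1-methylpiperidin-2-yl]phenoxy}-3-phenylpropanoic acid | CN1CCCC[C@@H]1c1c(OCc2ccccc2)cc(O[C@@H](CC(=O)O)c2ccccc2)cc1OCc1ccccc1 | intermediate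
16 | mixed anhydride of 15 with trifluoroacetic acid (present as its ammonium trifluoroacetate) | CN1CCCC[C@@H]1c1c(OCc2ccccc2)cc(O[C@@H](CC(=O)OC(=O)C(F)(F)F)c2ccccc2)cc1OCc1ccccc1 | intermediate
17 | (S)-5,7-bis(benzyloxy)-6-[(R)-1-methylpiperidin-2-yl]-2-phenylchroman-4-one | CN1CCCC[C@@H]1c1c(OCc2ccccc2)cc2c(c1OCc1ccccc1)C(=O)C[C@@H](c1ccccc1)O2 | intermediate
18 | (S)-5,7-dihydroxy-6-[(R)-1-methylpiperidin-2-yl]-2-phenylchroman-4-one | CN1CCCC[C@@H]1c1c(O)cc2c(c1O)C(=O)C[C@@H](c1ccccc1)O2 | target

**Step count and risks**

Total step count: 11. Longest linear sequence: 10 steps (steps 1–3 and 5–11, from 1 to 18); step 4 is the side branch that supplies the Grignard reagent.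

Steps most likely to fail:

1. Step 5. An ortho benzyloxy oxygen may bind magnesium in place of the sulfinyl oxygen and lower the facial selectivity, or N-alkylation of the hindered sulfinamide anion may stall. The fallback sets out from 5 and separates addition from ring closure. Reagent 7 is added in toluene at −78 °C and the mixture is quenched with aqueous NH4Cl without base, which should give the open-chain adduct (S)-N-{(R)-1-[2,6-bis(benzyloxy)-4-(triisopropylsilyloxy)phenyl]-5-chloropentyl}-2-methylpropane-2-sulfinamide F1, whose diastereomers can be separated on silica. HCl in dioxane/MeOH at 0 °C then removes the auxiliary to give (R)-1-[2,6-bis(benzyloxy)-4-(triisopropylsilyloxy)phenyl]-5-chloropentan-1-amine hydrochloride F2. K2CO3 and NaI in MeCN at 60 °C close the ring through the free primary amine (6-exo-tet N-alkylation) to (R)-2-[2,6-bis(benzyloxy)-4-(triisopropylsilyloxy)phenyl]piperidine F3. F3 is methylated with HCHO/NaBH(OAc)3 as in the second stage of step 6, and the route is rejoined at 11.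

2. Step 10. Acid may erode C2 by ionisation of the benzylic aryl ether, epimerise C2' through the electron-rich benzylic ammonium, or strip a benzyl ether before acylation is complete. The fallback sets out from 15 and closes ring C without acid by a Parham cyclisation. N-Bromosuccinimide in MeCN at 0 °C, with one equivalent of CF3CO2H to keep the amine protonated, should brominate one of the two equivalent free ring-A positions to give (S)-3-{2-bromo-3,5-bis(benzyloxy)-4-[(R)-1-methylpiperidin-2-yl]phenoxy}-3-phenylpropanoic acid F4. n-BuLi (2.2 equiv) in THF at −78 °C then forms the lithium carboxylate and exchanges bromine for lithium, and the aryllithium adds to the carboxylate; aqueous work-up should give 17.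

3. Step 11. Over-reduction may occur: hydrogenolysis of the ring benzylic C2–O1 or C2'–N1' bond, or reduction of the C4 ketone, may compete with O-debenzylation. The fallback sets out from 17 and avoids hydrogen altogether. BCl3 with pentamethylbenzene as cation scavenger in CH2Cl2 at −78 °C cleaves both benzyl ethers and should give 18 directly; this fallback makes no new compound (F0).

**Further compounds**

F1 | step 5 | (S)-N-{(R)-1-[2,6-bis(benzyloxy)-4-(triisopropylsilyloxy)phenyl]-5-chloropentyl}-2-methylpropane-2-sulfinamide | CC(C)(C)[S@](=O)N[C@H](CCCCCl)c1c(OCc2ccccc2)cc(O[Si](C(C)C)(C(C)C)C(C)C)cc1OCc1ccccc1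
F2 | step 5 | (R)-1-[2,6-bis(benzyloxy)-4-(triisopropylsilyloxy)phenyl]-5-chloropentan-1-amine hydrochloride | [Cl-].[NH3+][C@H](CCCCCl)c1c(OCc2ccccc2)cc(O[Si](C(C)C)(C(C)C)C(C)C)cc1OCc1ccccc1
F3 | step 5 | (R)-2-[2,6-bis(benzyloxy)-4-(triisopropylsilyloxy)phenyl]piperidine | N1CCCC[C@@H]1c1c(OCc2ccccc2)cc(O[Si](C(C)C)(C(C)C)C(C)C)cc1OCc1ccccc1
F4 | step 10 | (S)-3-{2-bromo-3,5-bis(benzyloxy)-4-[(R)-1-methylpiperidin-2-yl]phenoxy}-3-phenylpropanoic acid | CN1CCCC[C@@H]1c1c(OCc2ccccc2)cc(O[C@@H](CC(=O)O)c2ccccc2)c(Br)c1OCc1ccccc1
F0 | step 11 | none | none
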